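Run Monday's, not Friday's, if you want the higher product at 30 min, and leave its bath at 110 °C. Here is what you inherit.

in all of them: substrate 0.078 M
- maple: coupling partner 4 equiv; free catalyst 0.28 mol%; temperature 65 °C; run made earlier
- cedar: coupling partner 4 equiv; free catalyst 0.68 mol%; temperature 90 °C; run made earlier
- Monday's: coupling partner 4.00 equiv; free catalyst 0.25 mol%; at 110 °C throughout; time 30 min
- Friday's: coupling partner 4.00 equiv; free catalyst 0.5 mol%; at 110 °C until 6.0 min, from then on at 70 °C; time 30 min

| run | time / min | product / % | substrate / % |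
|---|---|---|---|
| maple | 12.0 | 7.0 | 92.8 |
| maple | 25.0 | 14.3 | 84.9 |
| maple | 40.0 | 23.1 | 76.3 |
| maple | 80.0 | 44.4 | 56.6 |
| maple | 150 | 73.2 | 27.4 |
| cedar | 4.00 | 24.6 | 74.6 |
| cedar | 6.00 | 36.5 | 63.6 |
| cedar | 10.0 | 54.1 | 44.4 |
| cedar | 20.0 | 84.4 | 15.7 |
| cedar | 40.0 | 98.9 | 1.0 |

(each reading ± 0.5 percentage points)

- which one finishes higher in amount of product, in percent of the substrate charged ("neither" within 2 percentage points) (Monday's / Friday's / neither)
- amount of product at the end, in percent of the substrate charged, Monday's
- amount of product at the end, in percent of the substrate charged, Friday's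

In both earlier runs, substrate and product together stay close to the charge. With 4.00 equiv of coupling partner, I take substrate as the limiting reagent. Read each run as a pseudo-first-order constant k, the logarithm of charged over remaining substrate, divided by time. Maple's last reading gives 0.00863 min⁻¹, and cedar at 20.0 min gives 0.0926 min⁻¹. If k goes with loading, the two temperatures give an apparent activation energy of 60.7 kJ mol⁻¹. That gives φ = 9.20, the exchange rate: the minutes at 70 °C that do the work of one minute at 110 °C at equal loading.

Friday's has twice Monday's loading, but after 6.0 min it goes cold. Its time therefore counts as 17.2 min of Monday's flask, less than Monday's 30 min. Do not cool Monday's flask: each cold minute counts as 1/φ of a hot one. Extrapolating k to 110 °C, my own reckoning puts Monday's at 94.6% and Friday's at 81.2%.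

The forecast also names Monday's, but lower than mine: 93% (82% to 98%) for Monday's and 80% (71% to 88%) for Friday's. It warns that “catalyst order and temperature are confounded in the data”.

Monday's ended at 83.9% and Friday's at 73.4%, so Monday's leads, with the two results 9.1 percentage points and 6.6 points under the forecast.

    coupling partner + free catalyst ⇌ catalyst intermediate A (K = 7.00 M⁻¹, k = 61.0 M⁻¹ s⁻¹, Ea = 39.0 kJ mol⁻¹, ΔH = −35.0 kJ mol⁻¹)
    catalyst intermediate A → catalyst intermediate B (k = 72.0 s⁻¹, Ea = 80.0 kJ mol⁻¹)
    substrate + catalyst intermediate B ⇌ catalyst intermediate C (K = 4.90 M⁻¹, k = 35.0 M⁻¹ s⁻¹, Ea = 66.0 kJ mol⁻¹, ΔH = −29.0 kJ mol⁻¹)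
    catalyst intermediate C ⇌ catalyst intermediate D (K = 0.910, k = 190 s⁻¹, Ea = 81.0 kJ mol⁻¹, ΔH = −47.0 kJ mol⁻¹)
    catalyst intermediate D ⇌ free catalyst + product (K = 0.0360 M, k = 2.20 s⁻¹, Ea = 86.0 kJ mol⁻¹, ΔH = 4.00 kJ mol⁻¹)
    (constants at 110 °C)

Monday's flask, with 16% of its substrate left, gives k = 0.0609 min⁻¹. With φ, that puts Friday's product at 64.9%, against the 73.4% found. The neighbour is Friday's flask read at 20 min. Its 14.0 min of cold time bring it to 15.0 min of Monday's flask, so the reckoning gives 59.9% product. Read at that time, the flask holds 64.6% product, with 35% of its substrate left.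

All runs come from a simulation with made-up constants; noise was put on by code.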